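## Retrosynthetic overview

1. Manumycin G ⇐ hydroxyl-directed (syn) epoxidation of the C5=C6 enone of a (4R)-p-quinol; the oxirane is the last ring formed.
2. The p-quinol ⇐ enantioselective para-hydroxylative dearomatisation of the fully assembled aminophenol "proto-manumycin G" (arene hydroxylation, then epoxidation, the order of the presumed biosynthetic end-game); the six-membered ring is carried as a benzene ring throughout.
3. Proto-manumycin G ⇐ N-acylation of a 3-amino-4-hydroxyphenyl trienamide with 8-methylnonatrienoic acid (vinylogous HWE from 4-methylpent-2-enal).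
4. Cyclopentenone (C5N) ring ⇐ Dieckmann-type C-acylation of an N-acyl 5-aminolevulinate, the chemical counterpart of the biosynthetic cyclisation of 5-aminolevulinate; it is the first ring formed.
5. Aryl trienoic acid ⇐ Wittig plus vinylogous HWE on 4-fluoro-3-nitrobenzaldehyde (F = latent phenol, NO2 = latent amine); no protecting groups.

Assumption: the SMILES is taken at face value, i.e. all-E chains, the C5N unit written as its enol, and a (4S,5R,6S) core with hydroxyl and oxirane on the same face (core numbering: C1 ketone, C2 C–N, C3 CH, C4 C–OH, C5/C6 oxirane carbons).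

## Route

Step 1
Reactants: 1 4-fluoro-3-nitrobenzaldehyde; 2 (triphenylphosphoranylidene)acetaldehyde
Product: 3 (2E)-3-(4-fluoro-3-nitrophenyl)prop-2-enal
Conditions: 2 (1.0 equiv), PhMe, 80 °C
Reagents that add atoms: none
Why: Wittig olefination with a formyl-stabilised ylide gives the E-enal, and the nitro-activated benzaldehyde reacts much faster than the product enal, so one equivalent of ylide keeps double homologation low.

Step 2
Reactants: 3 (2E)-3-(4-fluoro-3-nitrophenyl)prop-2-enal; 4 triethyl 4-phosphonocrotonate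
Product: 6 (2E,4E,6E)-7-(4-hydroxy-3-nitrophenyl)hepta-2,4,6-trienoic acid, via ethyl 7-(4-fluoro-3-nitrophenyl)heptatrienoate 5 (not isolated)
Conditions: 4, NaH, THF, 0 °C, then 3, −20 °C → rt; then KOH (aq), DMSO, 50 °C; HCl (aq) to pH 2
Reagents that add atoms: potassium hydroxide, [K+].[OH-]
Why: Vinylogous Horner–Wadsworth–Emmons olefination gives the all-E trienoate (new C4=C5 bond E), and hydroxide then saponifies the ester and displaces the fluoride ortho to the nitro group by SNAr, so the phenol is unmasked only after the olefinations are over.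

Step 3
Reactants: 6 (2E,4E,6E)-7-(4-hydroxy-3-nitrophenyl)hepta-2,4,6-trienoic acid; 7 methyl 5-amino-4-oxopentanoate hydrochloride (methyl 5-aminolevulinate hydrochloride)
Product: 8 methyl 5-[[(2E,4E,6E)-7-(4-hydroxy-3-nitrophenyl)hepta-2,4,6-trienoyl]amino]-4-oxopentanoate
Conditions: EDC·HCl, HOBt, N-methylmorpholine (added slowly), DMF, 0 °C → rt
Reagents that add atoms: none
Why: Carbodiimide/HOBt amide coupling in which the α-amino ketone is freed from its salt only gradually, so acylation outruns its self-condensation, and any aryl ester formed at the nitrophenol is itself an active ester that ends up as the amide.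

Step 4
Reactants: 8 methyl 5-[[(2E,4E,6E)-7-(4-hydroxy-3-nitrophenyl)hepta-2,4,6-trienoyl]amino]-4-oxopentanoate
Product: 9 (2E,4E,6E)-N-(2-hydroxy-5-oxocyclopent-1-en-1-yl)-7-(4-hydroxy-3-nitrophenyl)hepta-2,4,6-trienamide
Conditions: t-BuOK (4 equiv), THF, 0 °C → rt; HCl (aq)
Reagents that add atoms: none
Why: Proposed new method: after deprotonation of the nitrophenol, t-BuOK reversibly forms the enolate at the methylene flanked by the ketone and the amide nitrogen, which attacks the methyl ester 5-exo-trig and loses methoxide to give the 2-acylamino-cyclopentane-1,3-dione, whose deprotonation (pKa about 5) makes the step irreversible and drains any imide formed by N-attack; the trienamide has no enolisable hydrogen, and the closest known reaction is the Dieckmann-type (intramolecular Claisen) cyclisation of 4-oxoalkanoate esters to 2-substituted cyclopentane-1,3-diones.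

Step 5
Reactants: 9 (2E,4E,6E)-N-(2-hydroxy-5-oxocyclopent-1-en-1-yl)-7-(4-hydroxy-3-nitrophenyl)hepta-2,4,6-trienamide
Product: 10 (2E,4E,6E)-7-(3-amino-4-hydroxyphenyl)-N-(2-hydroxy-5-oxocyclopent-1-en-1-yl)hepta-2,4,6-trienamide
Conditions: Zn dust, AcOH, THF, 0 °C → rt, under Ar
Reagents that add atoms: none
Why: Dissolving-metal reduction of the aryl nitro group to the aniline, which leaves the conjugated trienamide and the enolised 1,3-dione untouched; the air-sensitive aminophenol is used at once.

Step 6
Reactants: 11 (2E)-4-methylpent-2-enal; 4 triethyl 4-phosphonocrotonate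
Product: 13 (2E,4E,6E)-8-methylnona-2,4,6-trienoic acid, via ethyl 8-methylnonatrienoate 12 (not isolated)
Conditions: LiOH·H2O, 4 Å MS, THF, reflux; then LiOH, H2O/MeOH, rt; HCl (aq)
Reagents that add atoms: lithium hydroxide, [Li+].[OH-]
Why: Vinylogous Horner–Wadsworth–Emmons olefination under mild lithium hydroxide conditions (new C4=C5 bond E, the other two E from the reagents), followed by saponification in the same pot.

Step 7
Reactants: 10 (2E,4E,6E)-7-(3-amino-4-hydroxyphenyl)-N-(2-hydroxy-5-oxocyclopent-1-en-1-yl)hepta-2,4,6-trienamide; 13 (2E,4E,6E)-8-methylnona-2,4,6-trienoic acid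
Product: 15 proto-manumycin G [(2E,4E,6E)-N-{2-hydroxy-5-[(1E,3E,5E)-7-[(2-hydroxy-5-oxocyclopent-1-en-1-yl)amino]-7-oxohepta-1,3,5-trien-1-yl]phenyl}-8-methylnona-2,4,6-trienamide], via 8-methylnonatrienoyl chloride 14 (not isolated)
Conditions: 13, (COCl)2, cat. DMF, CH2Cl2, 0 °C, evaporate; then 10, NaHCO3, THF/H2O, 0 °C
Reagents that add atoms: none
Why: Acid chloride formation followed by Schotten–Baumann acylation, in which at pH about 8 the arylamine is by far the best nucleophile, the phenol is not ionised, and the C5N enolate gives at most a labile enol ester that hydrolyses in the same medium.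

Step 8
Reactants: 15 proto-manumycin G
Product: 16 (4R)-4-hydroxy-proto-manumycin G [(2E,4E,6E)-N-{(3R)-3-hydroxy-3-[(1E,3E,5E)-7-[(2-hydroxy-5-oxocyclopent-1-en-1-yl)amino]-7-oxohepta-1,3,5-trien-1-yl]-6-oxocyclohexa-1,4-dien-1-yl}-8-methylnona-2,4,6-trienamide]
Conditions: C2-symmetric 2-iodo-1,3-bis[1-(mesitylcarbamoyl)ethoxy]benzene (1.1 equiv, of the handedness that delivers 4R), mCPBA (1.05 equiv), AcOH, CH2Cl2, rt, 2 h; then 15, MeCN/H2O 9:1, 0 °C
Reagents that add atoms: water, O
Why: Proposed new method: the phenol exchanges onto the pre-formed C2-symmetric aryl-λ3-iodane (no free peracid left to touch the polyenes), and water attacks the para carbon that carries the triene with loss of the iodoarene, one face being shielded by the lactamide arms (which can hydrogen-bond to the ortho amide N–H) so that C4 is set as R; ipso attack is favoured because the triene ends in an electron-poor amide; the closest known reactions are the PhI(OAc)2 para-dearomatisation of 2-acylaminophenols and the chiral-aryl-iodide hydroxylative dearomatisation of 2,4-disubstituted phenols to p-quinols; the sense of induction must be confirmed in the first run.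

Step 9
Reactants: 16 (4R)-4-hydroxy-proto-manumycin G
Product: 17 manumycin G [(2E,4E,6E)-N-{(1S,5S,6R)-5-hydroxy-5-[(1E,3E,5E)-7-[(2-hydroxy-5-oxocyclopent-1-en-1-yl)amino]-7-oxohepta-1,3,5-trien-1-yl]-2-oxo-7-oxabicyclo[4.1.0]hept-3-en-3-yl}-8-methylnona-2,4,6-trienamide]
Conditions: t-BuOOH (1.5 equiv, decane), DBU (2.2 equiv), CH2Cl2/THF, −20 → 0 °C; pH 4 buffer
Reagents that add atoms: tert-butyl hydroperoxide, CC(C)(C)OO
Why: Weitz–Scheffer nucleophilic epoxidation in which t-BuOO− adds to C5 of the unsubstituted enone (the amido-substituted C2=C3 enone and the trienamides are far less electrophilic) and is delivered on the face of the C4 hydroxyl by hydrogen bonding and away from the bulky trienyl group, which sets 5R,6S; C4 is untouched and changes from R to S only because the CIP rank of C5 rises.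

## Compound list

1 | 4-fluoro-3-nitrobenzaldehyde | O=Cc1ccc(F)c([N+](=O)[O-])c1 | starting material
2 | (triphenylphosphoranylidene)acetaldehyde | O=CC=P(c1ccccc1)(c1ccccc1)c1ccccc1 | starting material
3 | (2E)-3-(4-fluoro-3-nitrophenyl)prop-2-enal | O=C/C=C/c1ccc(F)c([N+](=O)[O-])c1 | intermediate
4 | triethyl 4-phosphonocrotonate [ethyl (2E)-4-(diethoxyphosphoryl)but-2-enoate] | CCOC(=O)/C=C/CP(=O)(OCC)OCC | starting material
5 | ethyl (2E,4E,6E)-7-(4-fluoro-3-nitrophenyl)hepta-2,4,6-trienoate | CCOC(=O)/C=C/C=C/C=C/c1ccc(F)c([N+](=O)[O-])c1 | intermediate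
6 | (2E,4E,6E)-7-(4-hydroxy-3-nitrophenyl)hepta-2,4,6-trienoic acid | O=C(O)/C=C/C=C/C=C/c1ccc(O)c([N+](=O)[O-])c1 | intermediate
7 | methyl 5-amino-4-oxopentanoate hydrochloride | COC(=O)CCC(=O)CN.Cl | starting material
8 | methyl 5-[[(2E,4E,6E)-7-(4-hydroxy-3-nitrophenyl)hepta-2,4,6-trienoyl]amino]-4-oxopentanoate | COC(=O)CCC(=O)CNC(=O)/C=C/C=C/C=C/c1ccc(O)c([N+](=O)[O-])c1 | intermediate
9 | (2E,4E,6E)-N-(2-hydroxy-5-oxocyclopent-1-en-1-yl)-7-(4-hydroxy-3-nitrophenyl)hepta-2,4,6-trienamide | O=C(/C=C/C=C/C=C/c1ccc(O)c([N+](=O)[O-])c1)NC1=C(O)CCC1=O | intermediate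
10 | (2E,4E,6E)-7-(3-amino-4-hydroxyphenyl)-N-(2-hydroxy-5-oxocyclopent-1-en-1-yl)hepta-2,4,6-trienamide | Nc1cc(/C=C/C=C/C=C/C(=O)NC2=C(O)CCC2=O)ccc1O | intermediate
11 | (2E)-4-methylpent-2-enal | CC(C)/C=C/C=O | starting material
12 | ethyl (2E,4E,6E)-8-methylnona-2,4,6-trienoate | CCOC(=O)/C=C/C=C/C=C/C(C)C | intermediate
13 | (2E,4E,6E)-8-methylnona-2,4,6-trienoic acid | CC(C)/C=C/C=C/C=C/C(=O)O | intermediate
14 | (2E,4E,6E)-8-methylnona-2,4,6-trienoyl chloride | CC(C)/C=C/C=C/C=C/C(=O)Cl | intermediate
15 | proto-manumycin G (aromatic aminophenol precursor) | CC(C)/C=C/C=C/C=C/C(=O)Nc1cc(/C=C/C=C/C=C/C(=O)NC2=C(O)CCC2=O)ccc1O | intermediate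
16 | (4R)-4-hydroxy-proto-manumycin G (p-quinol) | CC(C)/C=C/C=C/C=C/C(=O)NC1=C[C@@](O)(/C=C/C=C/C=C/C(=O)NC2=C(O)CCC2=O)C=CC1=O | intermediate
17 | manumycin G, (4S,5R,6S) | CC(C)/C=C/C=C/C=C/C(=O)NC1=C[C@@](O)(/C=C/C=C/C=C/C(=O)NC2=C(O)CCC2=O)[C@@H]2O[C@@H]2C1=O | target

## Step count and risks

Total step count: 9.
Longest linear sequence: 8 steps (1, 2, 3, 4, 5, 7, 8, 9); step 6 is the side branch.

The three steps most likely to fail:

**Step 8 (enantioselective dearomative hydroxylation).** The level and sense of asymmetric induction are unknown for this substrate. The iodane may also oxidise the C5N enol, water may add along the triene instead of at the ipso carbon, or an o-quinone imide may form. Fallback: setting out from 15, oxidise with achiral PhI(OAc)2 in MeCN/H2O to the racemic quinol F1, and move the enantio-determining event into the epoxidation. A catalyst-controlled nucleophilic epoxidation (cinchona-derived phase-transfer catalyst, t-BuOOH, aqueous NaOH/toluene) is run to about half conversion as a kinetic resolution. The (R)-enantiomer, for which hydroxyl direction and catalyst are matched, goes to 17, where the fallback rejoins the route; the unreacted (S)-quinol F2 is separated. The cost is at most 50% yield in the last operation.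

**Step 4 (cyclisation of the N-acyl aminolevulinate).** Imide formation with loss of the trienoyl group, or intermolecular aldol chemistry, may outrun the C-acylation. Fallback: setting out from 6, give up the ring formation on the acyclic amide and attach a pre-formed ring. Commercial cyclopentane-1,3-dione is nitrosated (NaNO2, aqueous HCl) to 2-(hydroxyimino)cyclopentane-1,3-dione F3. Hydrogenation (H2, Pd/C, HCl, MeOH) gives 2-amino-3-hydroxycyclopent-2-en-1-one hydrochloride F4, which is coupled with acid 6 (EDC, HOBt, N-methylmorpholine) to come back to the route at 9.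

**Step 7 (N-acylation beside a free phenol and the C5N enol).** O-acylation of the enolate, or oxidation of the aminophenol 10, may erode the yield. Fallback: setting out from 6, install the upper chain before the C5N ring exists. Zn/AcOH reduction of 6 gives (2E,4E,6E)-7-(3-amino-4-hydroxyphenyl)hepta-2,4,6-trienoic acid F5. Schotten–Baumann acylation with 14 gives the bis-chain acid F6. EDC coupling with 7 gives the keto ester F7, and t-BuOK cyclisation as in step 4 (both amide N–H groups deprotonated, which protects the trienamides) comes back to the route at 15.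

## Further compounds

F1 | step 8 | racemic 4-hydroxy-proto-manumycin G (p-quinol) | CC(C)/C=C/C=C/C=C/C(=O)NC1=CC(O)(/C=C/C=C/C=C/C(=O)NC2=C(O)CCC2=O)C=CC1=O
F2 | step 8 | (4S)-4-hydroxy-proto-manumycin G (unreacted enantiomer) | CC(C)/C=C/C=C/C=C/C(=O)NC1=C[C@](O)(/C=C/C=C/C=C/C(=O)NC2=C(O)CCC2=O)C=CC1=O
F3 | step 4 | 2-(hydroxyimino)cyclopentane-1,3-dione | O=C1CCC(=O)C1=NO
F4 | step 4 | 2-amino-3-hydroxycyclopent-2-en-1-one hydrochloride | NC1=C(O)CCC1=O.Cl
F5 | step 7 | (2E,4E,6E)-7-(3-amino-4-hydroxyphenyl)hepta-2,4,6-trienoic acid | Nc1cc(/C=C/C=C/C=C/C(=O)O)ccc1O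
F6 | step 7 | (2E,4E,6E)-7-[4-hydroxy-3-[[(2E,4E,6E)-8-methylnona-2,4,6-trienoyl]amino]phenyl]hepta-2,4,6-trienoic acid | CC(C)/C=C/C=C/C=C/C(=O)Nc1cc(/C=C/C=C/C=C/C(=O)O)ccc1O
F7 | step 7 | methyl 5-[[(2E,4E,6E)-7-[4-hydroxy-3-[[(2E,4E,6E)-8-methylnona-2,4,6-trienoyl]amino]phenyl]hepta-2,4,6-trienoyl]amino]-4-oxopentanoate | CC(C)/C=C/C=C/C=C/C(=O)Nc1cc(/C=C/C=C/C=C/C(=O)NCC(=O)CCC(=O)OC)ccc1O
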